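**Early times.** At early times the target peak stays within its scatter: Wednesday's run reads 1% at 0.500 h and Monday's reads 1% at 1.00 h, with a scatter of 2 percentage points. Then both runs climb steadily, so I take a lag of 0.500 h.

| setting | Wednesday's | Monday's | flask |
|---|---|---|---|
| starting material | 0.0050 M | 0.0075 M | 0.010 M |
| salt in the second phase | 0.040 M | 0.040 M | 0.0400 M |
| spent carrier | 1 mM | 1 mM | 1.0 mM |
| remark | run made earlier | run made earlier |  |
| time |  |  | 6.0 h |
| volume of the second phase over the first |  |  | 1.0 |

- Wednesday's (time / h: target / %, starting material / %): 0.500: 1, 101; 0.833: 2, 99; 1.33: 1, 96; 2.00: 5, 91; 3.00: 7, 89; 5.00: 14, 82; 8.00: 25, 71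
- Monday's (time / h: target / %, starting material / %): 1.00: 1, 95; 2.00: 9, 94; 3.00: 10, 89; 4.00: 12, 85; 5.00: 14, 78; 6.00: 18, 80; 8.00: 21, 73

(standard deviation of a reading: 2 percentage points)

- a species is counted by the starting material in it: one idle adduct counts as two
- amounts and yields of target count idle adduct too
- in the second phase: salt in the second phase, spent salt in the second phase; everything else is in the first
- charges count per volume of the first phase; a concentration in a rate is the amount of a species over the volume of its own phase; every rate counts per litre of the first phase
- steps that have been proposed: spent carrier + salt in the second phase <-> fresh carrier + spent salt in the second phase; starting material + fresh carrier -> target + spent carrier; target <-> isomer of the product; starting material + target <-> idle adduct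
- the earlier runs hold the two phases in the same ratio of volumes as the flask asked about
- in an amount of target, one idle adduct counts as one target

- amount of target in percent of the starting material charged, at 40 min, 2.0 h, 4.0 h and 6.0 h

**Zero line.** From run to run c(starting material) changes, while salt and spent carrier stay as charged. So take the pseudo-first-order case as the zero of the scale: a rate proportional to c(starting material) puts the percent curves of all charges on top of each other. At 8.00 h the target readings are 25% and 21%, a gap of 1.41 standard deviations of a difference. That gap doesn't take the runs off the zero line.

**Charge rate.** So pool them. The mean reading over the time after the lag gives 0.0307 h⁻¹ of the charge per hour; call this the charge rate. For the flask, charge rate times time after the lag gives 0.511%, 4.60%, 10.7% and 16.9%, and I commit to these.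

**Weak link.** The flat scale rests on one peak. The starting-material peak is read separately, and at 8.00 h its readings differ by 2 points, which is 0.707 standard deviations of a difference. The zero line stands.

**The forecast.** It gives 1.2%, 5%, 10.5% and 15.5%, with the rate rising “roughly to the power 0.7”. My reckoning holds the percent slope flat instead; at 6.0 h it stands higher than the forecast, and at 40 min it stands lower, with its lag of 0.500 h taken off the time.

**The equations.**

    spent carrier + salt in the second phase ⇌ fresh carrier + spent salt in the second phase (K = 0.450, k = 24.0 L mol⁻¹ h⁻¹)
    starting material + fresh carrier → target + spent carrier (k = 58.0 L mol⁻¹ h⁻¹)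
    target ⇌ isomer of the product (K = 1.40, k = 0.00500 h⁻¹)
    starting material + target ⇌ idle adduct, settled at all times (K = 30.0 L mol⁻¹)

**What it gives.** The flask gives 0.892%, 4.76%, 11.0% and 16.7%. From 4.0 h to 6.0 h it climbs 0.0285 h⁻¹ of the charge per hour, against the charge rate of 0.0307 h⁻¹, and that charge rate puts Wednesday's run at 13.8% at 5.00 h, where the reading is 14%. At 6.00 h in the flask, spent carrier has a half-life of 0.77 h by the forward step alone, far shorter than the 20 h of starting material. Fresh carrier is then made at 1.00 times the rate it is used, each step taken net, and holds 60.7% of the catalyst.

Readings and results were computed with constants of no real substance; noise was put on by code.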